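Atom labels follow kaurane numbering (ring A: C1–C5, C10; lactone: C7, C8, C9, C10, C20; ring C: C8, C9, C11–C14; ring D: C8, C14, C13, C16, C15). The route rests on a Diels–Alder disconnection of ring C. The quaternary carbon C8 is α to the lactone carbonyl C7 and carries C15; as C8=C9 of a spirocyclic 3-formyl-5,6-dihydropyran-2-one, released in situ by selenoxide elimination, it is a doubly activated dienophile. Buta-1,3-diene (C11–C14) adds across it, closing ring C through the C9–C11 and C8–C14 bonds and setting C8 and C9 at once. The Δ12 alkene and the C15 formyl group then allow ring D to be closed by a radical enyne cyclisation.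

Key step: step 9

Remark on the chemistry: 5 and 12 are written as their hydrogen-bonded hydroxymethylene tautomers; 13 and 15 are C8-epimer mixtures, which is harmless because that centre is destroyed in step 9.

Step 1
Reactants: 1 4,4-dimethylcyclohex-2-en-1-one
Product: 2 4,4-dimethylcyclohexa-2,5-dien-1-one
Conditions: DDQ, TsOH (cat.), 1,4-dioxane, reflux
Reagents that add atoms: none
Why: DDQ dehydrogenation of a 4,4-disubstituted cyclohexenone is an established route to the cross-conjugated dienone, and the quaternary C4 blocks aromatisation.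

Step 2
Reactants: 2 4,4-dimethylcyclohexa-2,5-dien-1-one; 3 potassium vinyltrifluoroborate
Product: 4 (R)-4,4-dimethyl-5-vinylcyclohex-2-en-1-one
Conditions: [Rh(cod)2]BF4 (3 mol%), (R)-BINAP (3.3 mol%), 3 (1.05 equiv), PhMe/H2O, 100 °C
Reagents that add atoms: potassium vinyltrifluoroborate (3), C=C[B-](F)(F)F.[K+]
Why: Hayashi–Miyaura rhodium-catalysed asymmetric 1,4-addition desymmetrises the prochiral dienone; (R)-BINAP, the enantiomer that gives (R)-3-substituted cyclohexanones from cyclohex-2-enone, should set C5 as drawn, and a second addition should be slowed because the catalyst-preferred face at C3 of 4 is shielded by the now axial C4 methyl group.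

Step 3
Reactants: 4 (R)-4,4-dimethyl-5-vinylcyclohex-2-en-1-one
Product: 5 (5R,6Z)-6-(hydroxymethylidene)-4,4-dimethyl-5-vinylcyclohex-2-en-1-one
Conditions: NaH, HCO2Et, EtOH (cat.), THF, 0 °C to rt; aq. HCl work-up
Reagents that add atoms: ethyl formate, CCOC=O
Why: Claisen formylation is regiospecific because kaurane C10 is the only enolisable position of 4 (C2 is vinylic, C4 quaternary); C5 is not touched.

Step 4
Reactants: 5 (5R,6Z)-6-(hydroxymethylidene)-4,4-dimethyl-5-vinylcyclohex-2-en-1-one; 6 methyl acrylate
Product: 7 methyl 3-[(1S,6R)-1-formyl-5,5-dimethyl-2-oxo-6-vinylcyclohex-3-en-1-yl]propanoate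
Conditions: DBU (0.2 equiv), MeCN, 0 °C to rt
Reagents that add atoms: methyl acrylate (6), C=CC(=O)OC
Why: Michael addition of the 2-formyl ketone creates quaternary C10; the acrylate should enter anti to the adjacent pseudoaxial vinyl group on C5, as acceptors do at C10 of related 5-substituted 4,4-dimethylcyclohexane systems, so that C9 ends trans and the formyl carbon C20 cis to the C5 substituent.

Step 5
Reactants: 7 methyl 3-[(1S,6R)-1-formyl-5,5-dimethyl-2-oxo-6-vinylcyclohex-3-en-1-yl]propanoate
Product: 9 (6S,11R)-10,10-dimethyl-11-vinyl-2-oxaspiro[5.5]undec-8-ene-3,7-dione, via hydroxy ester 8 (not isolated)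
Conditions: NaBH4, MeOH/THF, −78 °C; then CSA (cat.), PhMe, 50 °C
Reagents that add atoms: none
Why: Chemoselective borohydride reduction of the aldehyde (more electrophilic than the hindered enone carbonyl or the ester) followed by acid-catalysed δ-lactonisation of the hydroxy ester; no stereocentre is involved.

Step 6
Reactants: 9 (6S,11R)-10,10-dimethyl-11-vinyl-2-oxaspiro[5.5]undec-8-ene-3,7-dione
Product: 11 (6S,11R)-11-(dimethoxymethyl)-10,10-dimethyl-2-oxaspiro[5.5]undec-8-ene-3,7-dione, via aldehyde 10 (not isolated)
Conditions: O3, CH2Cl2/MeOH, −78 °C (Sudan Red 7B end-point); Me2S; then HC(OMe)3, TsOH·H2O (cat.), rt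
Reagents that add atoms: trimethyl orthoformate, COC(OC)OC; methanol, CO
Why: Ozonolysis should cleave the electron-rich vinyl group in preference to the electron-poor, hindered enone, and one-pot acetalisation masks the C6 aldehyde at once, which protects the α-stereocentre C5; the lactone is already closed, so C20–OH cannot form a cyclic acetal with C6.

Step 7
Reactants: 11 (6S,11R)-11-(dimethoxymethyl)-10,10-dimethyl-2-oxaspiro[5.5]undec-8-ene-3,7-dione
Product: 12 (4Z,6S,11R)-11-(dimethoxymethyl)-4-(hydroxymethylidene)-10,10-dimethyl-2-oxaspiro[5.5]undec-8-ene-3,7-dione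
Conditions: LiHMDS (2.2 equiv), THF, −78 °C; then CF3CH2OCHO; aq. HCl work-up
Reagents that add atoms: 2,2,2-trifluoroethyl formate, O=COCC(F)(F)F
Why: Kinetic Claisen formylation of the lactone lithium enolate introduces C15 at C8, the only acidic C–H position since the ring-A ketone has no enolisable hydrogen; the non-nucleophilic base avoids lactone opening and retro-aldol loss of C20.

Step 8
Reactants: 12 (4Z,6S,11R)-11-(dimethoxymethyl)-4-(hydroxymethylidene)-10,10-dimethyl-2-oxaspiro[5.5]undec-8-ene-3,7-dione
Product: 13 (6S,11R)-11-(dimethoxymethyl)-10,10-dimethyl-3,7-dioxo-4-(phenylselanyl)-2-oxaspiro[5.5]undec-8-ene-4-carbaldehyde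
Conditions: PhSeCl, pyridine, CH2Cl2, 0 °C
Reagents that add atoms: benzeneselenenyl chloride, Cl[Se]c1ccccc1
Why: α-Selenenylation of a 1,3-dicarbonyl compound with PhSeCl/pyridine occurs on carbon at C8 and needs no stereocontrol.

Step 9
Reactants: 13 (6S,11R)-11-(dimethoxymethyl)-10,10-dimethyl-3,7-dioxo-4-(phenylselanyl)-2-oxaspiro[5.5]undec-8-ene-4-carbaldehyde; 14 buta-1,3-diene
Product: 17 8-formyl Δ12-cyclohexene spirolactone (Diels–Alder adduct), via selenoxide 15 (not isolated), via formyl dihydropyranone 16 (not isolated)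
Conditions: mCPBA, NaHCO3, CH2Cl2, −78 to 0 °C; then buta-1,3-diene (excess), 25–40 °C, sealed tube
Reagents that add atoms: buta-1,3-diene (14), C=CC=C
Why: Oxidation of selenide 13 and syn-elimination of the selenoxide (only C9 offers an sp3 β-hydrogen) release dienophile 16, to which buta-1,3-diene adds in a normal-electron-demand, concerted but asynchronous [4+2] cycloaddition in which the bond to the β-carbon (C9–C11) leads and the C8–C14 bond completes ring C. The closest known reaction type is the Diels–Alder reaction of 2-formyl- and 2-alkoxycarbonyl-cycloalk-2-enones, including those with a quaternary carbon next to the β-position, with simple dienes. Ring C (C8–C9–C11–C12–C13–C14) is closed as a six-membered ring by intermolecular [4+2] annulation, cis-fused to the lactone. C8 and C9 are set together by the suprafacial addition, and their sense relative to C10 by approach of the diene to the lactone face syn to the flat C1 carbonyl, because the opposite face is covered by C5 with its CH(OMe)2 group and the axial C4 methyl group. The step needs chemoselectivity for C8=C9 over the ring-A enone, secured by double activation (C7 and C15) against a singly activated neopentyl C2=C3, and normal rather than hetero-Diels–Alder reactivity, which an electron-poor oxadiene shows towards an unactivated diene; regio- and endo/exo-selectivity do not arise with the symmetrical diene.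

Step 10
Reactants: 17 8-formyl Δ12-cyclohexene spirolactone (Diels–Alder adduct); 18 acetylene
Product: 20 15-acetoxy-15-ethynyl compound (propargylic acetate), via lithium alkoxide 19 (not isolated)
Conditions: HC≡CH (excess), n-BuLi, THF, −78 °C; add 17, −78 °C; then Ac2O, DMAP (cat.), −78 to 0 °C
Reagents that add atoms: lithium acetylide (from acetylene 18 and n-BuLi), [Li+].[C-]#C; acetic anhydride, CC(=O)OC(C)=O
Why: 1,2-Addition of lithium acetylide to the non-enolisable aldehyde with in situ O-acetylation; under non-chelating Felkin–Anh/Cornforth control (C15=O antiperiplanar to the lactone C7=O, attack anti to the bulky C9 branch) O-15 should end cis to C9, which is the endo 15-acetoxy configuration of the target.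

Step 11
Reactants: 20 15-acetoxy-15-ethynyl compound (propargylic acetate)
Product: 22 CNP0108627.4 (target), via vinylstannane 21 (not isolated)
Conditions: Bu3SnH (slow addition), AIBN, PhMe (high dilution), 90 °C; evaporate; then TsOH·H2O, acetone/H2O, rt
Reagents that add atoms: water, O
Why: Tin-mediated radical enyne cyclisation: Bu3Sn• adds to the terminal alkyne carbon C17, the C16 vinyl radical closes 5-exo-trig onto C13 of the Δ12 alkene from the only face the C8–C15 tether can reach (this fixes C13), Bu3SnH reduces the C12 radical, and TsOH then effects protodestannylation to the exocyclic methylene and hydrolysis of the acetal to the C6 aldehyde.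

Compound list
1 | 4,4-dimethylcyclohex-2-en-1-one | CC1(C)CCC(=O)C=C1 | starting material
2 | 4,4-dimethylcyclohexa-2,5-dien-1-one | CC1(C)C=CC(=O)C=C1 | intermediate
3 | potassium vinyltrifluoroborate | C=C[B-](F)(F)F.[K+] | starting material
4 | (R)-4,4-dimethyl-5-vinylcyclohex-2-en-1-one | O=C1C=CC(C)(C)[C@@H](C=C)C1 | intermediate
5 | (5R,6Z)-6-(hydroxymethylidene)-4,4-dimethyl-5-vinylcyclohex-2-en-1-one (enol form of the 2-formyl ketone) | O/C=C1\C(=O)C=CC(C)(C)[C@H]1C=C | intermediate
6 | methyl acrylate | C=CC(=O)OC | starting material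
7 | methyl 3-[(1S,6R)-1-formyl-5,5-dimethyl-2-oxo-6-vinylcyclohex-3-en-1-yl]propanoate (formyl cis, propanoate arm trans to vinyl) | O=C[C@@]1(CCC(=O)OC)C(=O)C=CC(C)(C)[C@H]1C=C | intermediate
8 | methyl 3-[(1S,6R)-1-(hydroxymethyl)-5,5-dimethyl-2-oxo-6-vinylcyclohex-3-en-1-yl]propanoate | OC[C@@]1(CCC(=O)OC)C(=O)C=CC(C)(C)[C@H]1C=C | intermediate (not isolated)
9 | (6S,11R)-10,10-dimethyl-11-vinyl-2-oxaspiro[5.5]undec-8-ene-3,7-dione | O=C1CC[C@]2(CO1)C(=O)C=CC(C)(C)[C@H]2C=C | intermediate
10 | (6S,11R)-10,10-dimethyl-3,7-dioxo-2-oxaspiro[5.5]undec-8-ene-11-carbaldehyde | O=C1CC[C@]2(CO1)C(=O)C=CC(C)(C)[C@H]2C=O | intermediate (not isolated)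
11 | (6S,11R)-11-(dimethoxymethyl)-10,10-dimethyl-2-oxaspiro[5.5]undec-8-ene-3,7-dione | O=C1CC[C@]2(CO1)C(=O)C=CC(C)(C)[C@H]2C(OC)OC | intermediate
12 | (4Z,6S,11R)-11-(dimethoxymethyl)-4-(hydroxymethylidene)-10,10-dimethyl-2-oxaspiro[5.5]undec-8-ene-3,7-dione (enol form of the 8-formyl lactone) | O=C1/C(=C\O)C[C@]2(CO1)C(=O)C=CC(C)(C)[C@H]2C(OC)OC | intermediate
13 | (6S,11R)-11-(dimethoxymethyl)-10,10-dimethyl-3,7-dioxo-4-(phenylselanyl)-2-oxaspiro[5.5]undec-8-ene-4-carbaldehyde (epimers at the selenium-bearing carbon) | O=CC1([Se]c2ccccc2)C[C@]3(COC1=O)C(=O)C=CC(C)(C)[C@H]3C(OC)OC | intermediate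
14 | buta-1,3-diene | C=CC=C | starting material
15 | selenoxide of 13 | O=CC1([Se](=O)c2ccccc2)C[C@]3(COC1=O)C(=O)C=CC(C)(C)[C@H]3C(OC)OC | intermediate (not isolated)
16 | (6S,11R)-11-(dimethoxymethyl)-10,10-dimethyl-3,7-dioxo-2-oxaspiro[5.5]undeca-4,8-diene-4-carbaldehyde | O=CC1=C[C@]2(COC1=O)C(=O)C=CC(C)(C)[C@H]2C(OC)OC | intermediate (not isolated)
17 | Diels–Alder adduct: spirolactone 16 annulated across C8–C9 with the C14–C13=C12–C11 unit; 8-formyl and H-9 cis, C11 and C14 on the lactone face syn to C1 | C1C=CC[C@@H]2[C@@]1(C=O)C(=O)OC[C@]23C(=O)C=CC(C)(C)[C@H]3C(OC)OC | intermediate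
18 | acetylene | C#C | starting material
19 | lithium alkoxide of the 15-ethynyl carbinol derived from 17 | C1C=CC[C@@H]2[C@@]1([C@@H](C#C)O[Li])C(=O)OC[C@]23C(=O)C=CC(C)(C)[C@H]3C(OC)OC | intermediate (not isolated)
20 | propargylic acetate: 17 with C15 as CH(OAc)–C≡CH, C15 configured as in the target | C1C=CC[C@@H]2[C@@]1([C@@H](C#C)OC(C)=O)C(=O)OC[C@]23C(=O)C=CC(C)(C)[C@H]3C(OC)OC | intermediate
21 | 17-(tributylstannyl) derivative of the target 6-dimethyl acetal (E/Z mixture at C16=C17) | CCCC[Sn](CCCC)(CCCC)C=C1[C@@H]2CC[C@@H]3[C@](C2)(C(=O)OC[C@]32C(=O)C=CC(C)(C)[C@H]2C(OC)OC)[C@@H]1OC(C)=O | intermediate (not isolated)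
22 | CNP0108627.4: 15-acetoxy-1,6-dioxo-6,7-seco-ent-kaura-2,16-dien-7,20-olide, 15-acetoxy group endo (anti to C14, cis to C9 on ring D) | C=C1[C@@H]2CC[C@@H]3[C@](C2)(C(=O)OC[C@]32C(=O)C=CC(C)(C)[C@H]2C=O)[C@@H]1OC(C)=O | target

Total step count: 11. Longest linear sequence: 11 steps (1 to 22).

Steps most likely to fail

1. Step 9. The transient 2-formyl enoate may oligomerise or be consumed by other pathways faster than unactivated butadiene adds at the hindered C9, giving slow or low-yielding cycloaddition. Fallback: starting from selenide 13, the same oxidation and elimination are run in the presence of 2-(trimethylsilyloxy)buta-1,3-diene. This electron-rich diene should react in a Mukaiyama–Michael/Michael (stepwise [4+2]) manifold, its nucleophilic terminus bonding to C9 and the ring again closing at C8–C14, to give the silyl enol ether adduct F1 with the oxygen on C12. CsF and PhNTf2 convert it regiospecifically into the enol triflate F2. Palladium-catalysed formate reduction (Pd(OAc)2, PPh3, HCO2H, Bu3N, DMF) removes the triflate and rejoins the route at 17.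

2. Step 10. Facial selectivity in the acetylide addition may be poor or reversed if lithium chelates the C15 and C7 carbonyl oxygens, which would deliver the C15 epimer. Fallback: starting from 17, acetylide addition with a protic quench gives the epimeric propargylic alcohols F3. Dess–Martin oxidation gives the ynone F4. Corey–Bakshi–Shibata reduction with the (S)-oxazaborolidine and catecholborane, in which the ethynyl group acts as the small substituent, should give the propargylic alcohol F5 with the required C15 configuration by reagent control. Acetylation (Ac2O, pyridine, DMAP) rejoins the route at 20.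

3. Step 11. The vinyl radical may close with the wrong regiochemistry (6-endo attack at C12, leading to a bicyclo[2.2.2]octane) or be reduced before it cyclises. Fallback: starting from 20, bromoboration of the terminal alkyne with B-bromo-9-BBN followed by protonolysis with acetic acid gives the 2-bromoallylic acetate F6. A reductive Heck cyclisation (Pd(OAc)2, PPh3, HCO2Na, Et4NCl, DMF, 80 °C), in which syn-carbopalladation can only proceed 5-exo onto C13 and formate reduces the C12–Pd bond, gives the bicyclic dimethyl acetal F7. Hydrolysis with TsOH·H2O in wet acetone rejoins the route at 22.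

Further compounds
F1 | step 9 | silyl enol ether adduct (12-trimethylsilyloxy analogue of 17) | C1C=C(O[Si](C)(C)C)C[C@@H]2[C@@]1(C=O)C(=O)OC[C@]23C(=O)C=CC(C)(C)[C@H]3C(OC)OC
F2 | step 9 | enol triflate (12-trifluoromethanesulfonyloxy analogue of 17) | C1C=C(OS(=O)(=O)C(F)(F)F)C[C@@H]2[C@@]1(C=O)C(=O)OC[C@]23C(=O)C=CC(C)(C)[C@H]3C(OC)OC
F3 | step 10 | propargylic alcohols (mixture of C15 epimers) | C1C=CC[C@@H]2[C@@]1(C(O)C#C)C(=O)OC[C@]23C(=O)C=CC(C)(C)[C@H]3C(OC)OC
F4 | step 10 | ynone (15-oxo-16-yne) | C1C=CC[C@@H]2[C@@]1(C(=O)C#C)C(=O)OC[C@]23C(=O)C=CC(C)(C)[C@H]3C(OC)OC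
F5 | step 10 | propargylic alcohol with the C15 configuration of 20 | C1C=CC[C@@H]2[C@@]1([C@@H](C#C)O)C(=O)OC[C@]23C(=O)C=CC(C)(C)[C@H]3C(OC)OC
F6 | step 11 | 2-bromoallylic acetate (16-bromo-16(17)-ene analogue of 20) | C1C=CC[C@@H]2[C@@]1([C@@H](C(Br)=C)OC(C)=O)C(=O)OC[C@]23C(=O)C=CC(C)(C)[C@H]3C(OC)OC
F7 | step 11 | 6-dimethyl acetal of the target | C=C1[C@@H]2CC[C@@H]3[C@](C2)(C(=O)OC[C@]32C(=O)C=CC(C)(C)[C@H]2C(OC)OC)[C@@H]1OC(C)=O
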